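**Retrosynthetic overview**
1. Ring A halides last: the tertiary C-3–Br and the secondary C-2–Cl (trans-diaxial) come from the C-2=C-3 alkene of deschloroelatol acetate by epoxidation, chloride opening and exchange of hydroxyl for bromide.
2. Key disconnection: the C-6–C-11 bond of ring B. Ring B closes on a monocyclic, bisabolene-type precursor by a bromonium-initiated, allylsilane-terminated cation–olefin spirocyclisation that copies the presumed biogenesis of the chamigrenes.
3. Enabling feature: in ring B the CHBr carbon (C-10) lies between the oxygenated C-9 and the C(CH3)2 carbon (C-11), and C-11 is bonded to the spiro atom C-6, whose other ring-B neighbour C-7 carries the exocyclic CH2. The array Br–C10–C11(CH3)2–C6–C7(=CH2) is a bromonium-opened prenyl unit trapped by a tetrasubstituted alkene.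
4. The cyclisation precursor is cut at C-8–C-9 into an α-selective allyl-metal reagent and (S)-2-bromo-3-chloro-3-methylbutanal (from prenol by enantioselective bromochlorination); its tertiary chloride is the latent bromonium ion.
5. Ring order: ring A first, by ring-closing metathesis after the geometry of the tetrasubstituted C-6=C-7 alkene has been fixed by anti-carbomagnesiation of an alkynol; ring B last, in the key step.

Key step: step 9

Remark (numbering): chamigrene numbering is used; ring A = C-1 to C-6 (C-2 bears Cl, C-3 bears Br and CH3), ring B = C-6 to C-11 (C-6 spiro, C-7 carries the exocyclic CH2 = C-14, C-9 OAc, C-10 Br, C-11 C(CH3)2); the target is (2S,3S,6R,9S,10R).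
Assumption: in step 6 the enantiomer of the Schiff-base ligand is chosen that gives the (2S)-bromochloride; should the opposite sense of induction be found, the mirror-image ligand is used.

**Route**

Step 1
Reactants: 1 prop-2-yn-1-ol (propargyl alcohol); 2 3-bromoprop-1-ene (allyl bromide)
Product: 3 hex-5-en-2-yn-1-ol
Conditions: CuI (5 mol %), K2CO3, Bu4NBr (cat.), DMF, 23 °C
Reagents that add atoms: none
Why: Copper-catalysed allylation of a terminal alkyne (the copper acetylide displaces the allylic bromide) should give the skipped enyne without touching the free hydroxyl; no stereocentre is formed.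

Step 2
Reactants: 3 hex-5-en-2-yn-1-ol
Product: 5 (2E)-3-iodo-2-[(trimethylsilyl)methyl]hexa-2,5-dien-1-ol (iodine cis to CH2OH), via cyclic alkenylmagnesium alkoxide 4 (not isolated)
Conditions: Me3SiCH2MgCl (3 equiv), CuI (10 mol %), THF, 0 to 23 °C; then I2, −78 to 0 °C
Reagents that add atoms: (trimethylsilyl)methylmagnesium chloride, C[Si](C)(C)C[Mg]Cl; iodine, II
Why: Copper-catalysed anti-carbomagnesiation of a 2-alkyn-1-ol: the magnesium alkoxide directs the CH2SiMe3 group to the alkyne carbon next to the carbinol and holds the new C–Mg bond in a five-membered chelate, so that iodinolysis with retention should leave iodine cis to CH2OH and the allyl group cis to CH2SiMe3, which fixes the geometry of the later C-6=C-7 alkene.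

Step 3
Reactants: 5 (2E)-3-iodo-2-[(trimethylsilyl)methyl]hexa-2,5-dien-1-ol; 6 4-bromo-2-methylbut-1-ene
Product: 8 (2Z)-6-methyl-3-(prop-2-en-1-yl)-2-[(trimethylsilyl)methyl]hepta-2,6-dien-1-ol (CH2OH cis to the 3-methylbut-3-enyl chain), via (3-methylbut-3-en-1-yl)zinc bromide 7 (not isolated)
Conditions: 6, Zn, LiCl, THF, 40 °C; then 5, Pd(dppf)Cl2 (5 mol %), THF, 50 °C
Reagents that add atoms: none
Why: Negishi coupling: oxidative addition of the alkenyl iodide to zerovalent palladium, transmetalation from zinc and reductive elimination proceed with retention of alkene geometry, so the chain that becomes C-5, C-4 and C-3 should end cis to CH2OH (the later C-8).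

Step 4
Reactants: 8 (2Z)-6-methyl-3-(prop-2-en-1-yl)-2-[(trimethylsilyl)methyl]hepta-2,6-dien-1-ol
Product: 9 (2Z)-2-(4-methylcyclohex-3-en-1-ylidene)-3-(trimethylsilyl)propan-1-ol (CH2OH cis to the ring CH2CH2 side)
Conditions: (H2IMes)(PCy3)Cl2Ru=CHPh (second-generation Grubbs catalyst, 3 mol %), CH2Cl2, 40 °C
Reagents that add atoms: none
Why: Ring-closing metathesis of the monosubstituted with the 1,1-disubstituted terminal alkene should close ring A as a trisubstituted cyclohexene with loss of ethene, while the tetrasubstituted alkene is inert to the ruthenium carbene and keeps its geometry.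

Step 5
Reactants: 9 (2Z)-2-(4-methylcyclohex-3-en-1-ylidene)-3-(trimethylsilyl)propan-1-ol
Product: 10 [(2E)-3-chloro-2-(4-methylcyclohex-3-en-1-ylidene)propyl](trimethyl)silane (CH2Cl cis to the ring CH2CH2 side)
Conditions: MsCl, 2,4,6-collidine, LiCl, DMF, 0 °C
Reagents that add atoms: lithium chloride, [Li+].[Cl-]
Why: Mesylation and SN2 displacement by chloride at the primary allylic carbon under collidine buffering should give the chloride without allylic transposition or protodesilylation (alcohol-to-chloride substitution).

Step 6
Reactants: 11 3-methylbut-2-en-1-ol (prenol)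
Product: 12 (2S)-2-bromo-3-chloro-3-methylbutan-1-ol
Conditions: NBS, ClTi(OiPr)3, chiral tridentate O,N,O Schiff-base ligand (salicylaldimine of a 1,2-amino alcohol, 20 mol %), hexanes, −20 °C
Reagents that add atoms: N-bromosuccinimide, O=C1CCC(=O)N1Br; chlorotitanium triisopropoxide, CC(C)O[Ti](Cl)(OC(C)C)OC(C)C
Why: Ligand-controlled, titanium-mediated enantioselective bromochlorination of an allylic alcohol: the alkoxide-bound titanium complex should direct bromonium formation to one alkene face and deliver chloride anti to the tertiary carbon, which sets the single stereocentre as 2S.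

Step 7
Reactants: 12 (2S)-2-bromo-3-chloro-3-methylbutan-1-ol
Product: 13 (2S)-2-bromo-3-chloro-3-methylbutanal
Conditions: Dess–Martin periodinane, CH2Cl2, 0 to 23 °C; used crude at once
Reagents that add atoms: none
Why: Dess–Martin oxidation is neutral and fast, so the α-bromo aldehyde should form without enolisation (loss of configuration) or β-elimination of chloride.

Step 8
Reactants: 10 [(2E)-3-chloro-2-(4-methylcyclohex-3-en-1-ylidene)propyl](trimethyl)silane; 13 (2S)-2-bromo-3-chloro-3-methylbutanal
Product: 15 (2Z,4S,5S)-5-bromo-6-chloro-6-methyl-2-(4-methylcyclohex-3-en-1-ylidene)-1-(trimethylsilyl)heptan-4-ol (C-8 cis to C-5; hydroxyl and bromine anti in the zigzag chain), via allylbarium chloride 14 (not isolated)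
Conditions: BaI2, LiC12H10 (lithium biphenylide), THF, 23 °C; then 10, −78 °C; then 13, −78 °C; AcOH, −78 °C
Reagents that add atoms: none
Why: Allylbarium reagents add to aldehydes through the unsubstituted (α) terminus with retention of the allyl geometry, and polar Felkin–Anh control by the α-bromine (bromine anti to the incoming nucleophile) should give the 4,5-anti bromohydrin, which sets C-9 as S (α-selective carbonyl allylation).

Step 9
Reactants: 15 (2Z,4S,5S)-5-bromo-6-chloro-6-methyl-2-(4-methylcyclohex-3-en-1-ylidene)-1-(trimethylsilyl)heptan-4-ol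
Product: 17 deschloroelatol, (6R,9S,10R)-10-bromochamigra-2,7(14)-dien-9-ol, via bromonium chloride 16 (not isolated)
Conditions: (CF3)2CHOH (0.005 M), 2,6-di-tert-butyl-4-methylpyridine, 0 to 23 °C
Reagents that add atoms: none
Why: In the ionising, weakly nucleophilic solvent the tertiary C-11–Cl bond should leave with anchimeric help from the antiperiplanar bromine to give the configurationally defined bromonium ion 16, which is opened at C-11 by C-6 of the allylsilane (anti SE2′), and the β-silyl cation then loses the silyl group to chloride so that only the exocyclic C-7=C-14 alkene can form. The closest known reaction types are the bromonium-initiated cation–olefin cyclisation started by solvolysis of an enantioenriched vicinal bromochloride and the allylsilane-terminated polyene cyclisation, and the step copies the presumed bisabolene-to-chamigrene biogenesis. Ring B closes in a 6-endo mode with respect to both the bromonium ion and the C-6=C-7 alkene through a chair transition state. C-6 is the only new stereocentre: bromine must be equatorial (anti to the forming C-11–C-6 bond), the hydroxyl is then axial, and the fixed alkene geometry places C-5 (cis to C-8) axial and C-1 equatorial on ring B, which should give 6R, while C-9 and C-10 are carried over unchanged. The step needs chemoselective ionisation (only C-11–Cl has a participating neighbour), carbon rather than oxygen capture of the bromonium ion (a free hydroxyl instead of an ester avoids acyloxonium formation) and survival of the allylsilane (the hindered pyridine acts as proton trap).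

Step 10
Reactants: 17 deschloroelatol
Product: 18 deschloroelatol acetate, (6R,9S,10R)-10-bromochamigra-2,7(14)-dien-9-yl acetate
Conditions: Ac2O, DMAP, pyridine, 23 °C
Reagents that add atoms: acetic anhydride, CC(=O)OC(C)=O
Why: Nucleophilic catalysis by DMAP should acetylate the hindered axial secondary alcohol without change at any stereocentre (acylation).

Step 11
Reactants: 18 deschloroelatol acetate
Product: 19 (2R,3S,6R,9S,10R)-10-bromo-2,3-epoxychamigr-7(14)-en-9-yl acetate (epoxide oxygen on the ring-A face of C-11, anti to C-7)
Conditions: mCPBA, CH2Cl2, −20 to 0 °C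
Reagents that add atoms: 3-chloroperoxybenzoic acid (mCPBA), OOC(=O)c1cccc(Cl)c1
Why: Prilezhaev epoxidation: the electron-rich trisubstituted C-2=C-3 alkene should react before the hindered 1,1-disubstituted exocyclic alkene, and the peracid should approach anti to the pseudoaxial C-7 on ring A, which sets C-2 (R) and C-3 (S).

Step 12
Reactants: 19 (2R,3S,6R,9S,10R)-10-bromo-2,3-epoxychamigr-7(14)-en-9-yl acetate
Product: 20 (2S,3S,6R,9S,10R)-10-bromo-2-chloro-3-hydroxychamigr-7(14)-en-9-yl acetate (Cl axial at C-2, OH axial at C-3, trans)
Conditions: pyridinium chloride, CHCl3, 23 °C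
Reagents that add atoms: pyridinium chloride, [Cl-].c1cc[nH+]cc1
Why: Mildly acid-assisted epoxide opening by chloride should follow the Fürst–Plattner rule, with SN2 attack at the secondary C-2 from the face opposite to oxygen (inversion, Cl axial) leaving the axial tertiary C-3 alcohol (trans-diaxial opening to a chlorohydrin).

Step 13
Reactants: 20 (2S,3S,6R,9S,10R)-10-bromo-2-chloro-3-hydroxychamigr-7(14)-en-9-yl acetate
Product: 22 9-acetylisoobtusol, (2S,3S,6R,9S,10R)-3,10-dibromo-2-chlorochamigr-7(14)-en-9-yl acetate, via tertiary bromooxalate 21 (not isolated)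
Conditions: (COBr)2, 2,6-di-tert-butyl-4-methylpyridine, CH2Cl2, −40 to 23 °C
Reagents that add atoms: oxalyl bromide, O=C(Br)C(=O)Br
Why: The tertiary bromooxalate should lose CO2 and CO by internal ionisation (SNi-type substitution of a halooxalate), and the cation, bridged on its rear face by the antiperiplanar axial chlorine at C-2, should be captured by bromide on the face that oxygen left, giving the trans-diaxial bromochloride with retention at C-3 while the acid-free medium spares the exocyclic alkene.

**Compound list**
1 | prop-2-yn-1-ol | OCC#C | starting material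
2 | 3-bromoprop-1-ene | C=CCBr | starting material
3 | hex-5-en-2-yn-1-ol | OCC#CCC=C | intermediate
4 | 3-(prop-2-en-1-yl)-4-[(trimethylsilyl)methyl]-2,5-dihydro-1,2-oxamagnesole (cyclic alkenylmagnesium alkoxide) | C[Si](C)(C)CC1=C(CC=C)[Mg]OC1 | intermediate (not isolated)
5 | (2E)-3-iodo-2-[(trimethylsilyl)methyl]hexa-2,5-dien-1-ol | OC/C(C[Si](C)(C)C)=C(\I)CC=C | intermediate
6 | 4-bromo-2-methylbut-1-ene | C=C(C)CCBr | starting material
7 | (3-methylbut-3-en-1-yl)zinc bromide | C=C(C)CC[Zn]Br | intermediate (not isolated)
8 | (2Z)-6-methyl-3-(prop-2-en-1-yl)-2-[(trimethylsilyl)methyl]hepta-2,6-dien-1-ol | OC/C(C[Si](C)(C)C)=C(\CCC(C)=C)CC=C | intermediate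
9 | (2Z)-2-(4-methylcyclohex-3-en-1-ylidene)-3-(trimethylsilyl)propan-1-ol | OC/C(C[Si](C)(C)C)=C1\CCC(C)=CC1 | intermediate
10 | [(2E)-3-chloro-2-(4-methylcyclohex-3-en-1-ylidene)propyl](trimethyl)silane | ClC/C(C[Si](C)(C)C)=C1\CCC(C)=CC1 | intermediate
11 | 3-methylbut-2-en-1-ol | CC(C)=CCO | starting material
12 | (2S)-2-bromo-3-chloro-3-methylbutan-1-ol | OC[C@H](Br)C(C)(C)Cl | intermediate
13 | (2S)-2-bromo-3-chloro-3-methylbutanal | O=C[C@H](Br)C(C)(C)Cl | intermediate
14 | allylbarium chloride from 10 (CH2BaCl cis to the ring CH2CH2 side) | Cl[Ba]C/C(C[Si](C)(C)C)=C1\CCC(C)=CC1 | intermediate (not isolated)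
15 | (2Z,4S,5S)-5-bromo-6-chloro-6-methyl-2-(4-methylcyclohex-3-en-1-ylidene)-1-(trimethylsilyl)heptan-4-ol | C[Si](C)(C)C/C(C[C@H](O)[C@H](Br)C(C)(C)Cl)=C1/CCC(C)=CC1 | intermediate
16 | bromonium chloride from 15 (bromine bridging C-10 and C-11) | C[Si](C)(C)C/C(C[C@H](O)[C@@H]2[Br+]C2(C)C)=C1/CCC(C)=CC1.[Cl-] | intermediate (not isolated)
17 | deschloroelatol, (6R,9S,10R)-10-bromochamigra-2,7(14)-dien-9-ol | C=C1C[C@H](O)[C@H](Br)C(C)(C)[C@@]12CCC(C)=CC2 | intermediate
18 | deschloroelatol acetate, (6R,9S,10R)-10-bromochamigra-2,7(14)-dien-9-yl acetate | C=C1C[C@H](OC(C)=O)[C@H](Br)C(C)(C)[C@@]12CCC(C)=CC2 | intermediate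
19 | (2R,3S,6R,9S,10R)-10-bromo-2,3-epoxychamigr-7(14)-en-9-yl acetate | C=C1C[C@H](OC(C)=O)[C@H](Br)C(C)(C)[C@@]12CC[C@]3(C)O[C@@H]3C2 | intermediate
20 | (2S,3S,6R,9S,10R)-10-bromo-2-chloro-3-hydroxychamigr-7(14)-en-9-yl acetate | C=C1C[C@H](OC(C)=O)[C@H](Br)C(C)(C)[C@@]12CC[C@](C)(O)[C@@H](Cl)C2 | intermediate
21 | tertiary bromooxalate of 20 (C-3 O–CO–CO–Br) | C=C1C[C@H](OC(C)=O)[C@H](Br)C(C)(C)[C@@]12CC[C@](C)(OC(=O)C(=O)Br)[C@@H](Cl)C2 | intermediate (not isolated)
22 | 9-acetylisoobtusol, (2S,3S,6R,9S,10R)-3,10-dibromo-2-chlorochamigr-7(14)-en-9-yl acetate | C=C1C[C@H](OC(C)=O)[C@H](Br)C(C)(C)[C@@]12CC[C@](C)(Br)[C@@H](Cl)C2 | target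

**Step count and risks**
Total step count: 13. Longest linear sequence: 11 steps (steps 1–5 and 8–13); steps 6 and 7 prepare the aldehyde 13.

The three steps most likely to fail:

Step 13. Ionisation next to the electron-withdrawing chlorine is slow, so proton loss from the tertiary cation (elimination) or attack on the exocyclic alkene may outrun bromide capture. The fallback sets out from 18 and bypasses 19 to 21. Chloroselenation with PhSeCl (CH2Cl2, −78 °C) is expected to give, under kinetic control and by trans-diaxial opening of the seleniranium ion formed on the face of C-11, the anti-Markovnikov adduct (2S,3S,6R,9S,10R)-10-bromo-2-chloro-3-(phenylselanyl)chamigr-7(14)-en-9-yl acetate F1. Without warming, Br2 (1 equiv, CH2Cl2, −78 °C) should convert the tertiary selenide into the bromide with loss of PhSeBr, the chlorine-bridged cation again being captured on the face that selenium left. This comes back to the route at 22.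

Step 8. The strongly basic allyl reagent may deprotonate the α-bromo aldehyde (loss of configuration, elimination of chloride), residual activated metal may reduce it, and the bromohydrin alkoxide may close to an epoxide. The fallback sets out from 10. Bu3SnLi (THF, −78 °C) should give tributyl[2-(4-methylcyclohex-3-en-1-ylidene)-3-(trimethylsilyl)propyl]stannane F2 with the geometry retained. Tin–lithium exchange (MeLi, THF, −78 °C) gives the allyllithium F3, and CeCl3 (−78 °C) the allylcerium dichloride F4, a far less basic reagent that also reacts through its less substituted terminus. Addition of 13 at −78 °C and an AcOH quench return to 15.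

Step 9. The allylsilane may be protodesilylated, or the bromonium ion captured by solvent or by the free hydroxyl, before the C–C bond forms; closure through a boat would give the wrong configuration at C-6. The fallback sets out from 15. Et3SiCl, imidazole, DMF gives the triethylsilyl ether of 15 F5. Halide abstraction in an aprotic medium (AgBF4, 2,6-di-tert-butyl-4-methylpyridine, CH2Cl2, −78 °C) should generate the bromonium tetrafluoroborate F6, which closes to the triethylsilyl ether of deschloroelatol F7. HF·pyridine (THF, 0 °C) removes the silyl group and returns to 17.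

Further compounds
F1 | step 13 | (2S,3S,6R,9S,10R)-10-bromo-2-chloro-3-(phenylselanyl)chamigr-7(14)-en-9-yl acetate | C=C1C[C@H](OC(C)=O)[C@H](Br)C(C)(C)[C@@]12CC[C@](C)([Se]c3ccccc3)[C@@H](Cl)C2
F2 | step 8 | tributyl[2-(4-methylcyclohex-3-en-1-ylidene)-3-(trimethylsilyl)propyl]stannane (CH2Sn cis to the ring CH2CH2 side) | CCCC[Sn](CCCC)(CCCC)C/C(C[Si](C)(C)C)=C1\CCC(C)=CC1
F3 | step 8 | allyllithium from F2 (CH2Li cis to the ring CH2CH2 side) | [Li]C/C(C[Si](C)(C)C)=C1\CCC(C)=CC1
F4 | step 8 | allylcerium dichloride from F3 (CH2Ce cis to the ring CH2CH2 side) | Cl[Ce](Cl)C/C(C[Si](C)(C)C)=C1\CCC(C)=CC1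
F5 | step 9 | triethylsilyl ether of 15 | C[Si](C)(C)C/C(C[C@H](O[Si](CC)(CC)CC)[C@H](Br)C(C)(C)Cl)=C1/CCC(C)=CC1
F6 | step 9 | bromonium tetrafluoroborate from F5 | C[Si](C)(C)C/C(C[C@H](O[Si](CC)(CC)CC)[C@@H]2[Br+]C2(C)C)=C1/CCC(C)=CC1.F[B-](F)(F)F
F7 | step 9 | triethylsilyl ether of deschloroelatol | C=C1C[C@H](O[Si](CC)(CC)CC)[C@H](Br)C(C)(C)[C@@]12CCC(C)=CC2
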